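Luzonoid A has its tertiary C8 hydroxyl (cyclopentane ring) on the same side as C1 of the dihydropyran ring, both being attached to the ring-fusion carbon C9, while the C1 acyloxy group lies on the opposite face. C8–O–C1 can therefore be closed as an oxetane and later opened at C1 with inversion by isovaleric acid. One intramolecular Paternò–Büchi reaction of a C8 ketone with the C1=C9 enol ether of a 4H-pyran forms C8–C9 and O–C1. This gives the cyclopentane, the oxetane acetal and the C1, C8 and C9 centres from the single C5 centre. The precursor is a 4H-pyran-3-carboxylate carrying at its sp3 carbon (C5) a 2-silyloxy-3-oxo-4-silyloxybutyl chain from 2-deoxy-D-ribose.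

Key step: step 8

Remarks on the chemistry
- Atoms are referred to by iridoid numbering (C1, O2, C3, C4, C5, C6, C7, C8, C9; C10 on C8, C11 on C4). Names of bicyclic compounds use cyclopenta[c]pyran locants (1, 4a, 6, 7, 7a = C1, C5, C7, C8, C9).
- Assumption: in step 5 the antipode of the chromium catalyst is the one that delivers the (2S,4S) acetal; the sense is assigned on a simple β-alkyl enal before use.
- The C1 configuration of 10, 12 and 13 is drawn as the endo (2,4-cis) adduct. It has no consequence, because C1 becomes sp2 in step 7.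
- The precursor keeps silyl ethers on O7 and O10. They carry no C–H bond γ to the carbonyl, so C5–H is the only γ-hydrogen the excited ketone can reach.
- The C4 ester is introduced after the ring is formed and C1=C9 is made without protic acid, because an acetal next to a vinylogous carbonate oxygen ionises slowly.

Step 1
Reactants: 1 2-deoxy-D-ribose
Product: 2 2-deoxy-D-ribono-1,4-lactone, (4S,5R)-4-hydroxy-5-(hydroxymethyl)oxolan-2-one
Conditions: Br2, H2O, 23 °C
Reagents that add atoms: none
Why: Bromine-water oxidation of the aldose hemiacetal to the aldonic acid, which closes to the five-membered lactone; the two carbinol centres (sugar C3 and C4, later C7 and C8) are not involved.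

Step 2
Reactants: 2 2-deoxy-D-ribono-1,4-lactone
Product: 4 (4S,5R)-5-{[(tert-butyldimethylsilyl)oxy]methyl}-4-[(triethylsilyl)oxy]oxolan-2-one, via 5-O-TBS lactone 3 (not isolated)
Conditions: TBSCl (1.05 equiv), imidazole, DMF, −20 → 0 °C; then TESCl, 0 → 23 °C
Reagents that add atoms: tert-butyldimethylsilyl chloride, CC(C)(C)[Si](C)(C)Cl; triethylsilyl chloride, CC[Si](CC)(CC)Cl
Why: Stepwise silyl ether formation in one flask: the hindered silyl chloride selects the primary hydroxyl, the smaller one then caps the secondary hydroxyl that becomes O7, and the lactone keeps the future O8 masked as the ring oxygen.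

Step 3
Reactants: 4 (4S,5R)-5-{[(tert-butyldimethylsilyl)oxy]methyl}-4-[(triethylsilyl)oxy]oxolan-2-one
Product: 5 (2R,3S)-1-[(tert-butyldimethylsilyl)oxy]-3-[(triethylsilyl)oxy]pentane-2,5-diol
Conditions: LiBH4, THF, 0 °C
Reagents that add atoms: none
Why: Borohydride reduction of the lactone to the 1,4-diol releases the former ring oxygen as the only free secondary hydroxyl (on the future C8) and creates no stereocentre; the cold, non-protic medium limits silyl migration.

Step 4
Reactants: 5 (2R,3S)-1-[(tert-butyldimethylsilyl)oxy]-3-[(triethylsilyl)oxy]pentane-2,5-diol; 6 (triphenylphosphoranylidene)acetaldehyde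
Product: 8 (2E,5S)-7-[(tert-butyldimethylsilyl)oxy]-6-oxo-5-[(triethylsilyl)oxy]hept-2-enal, via keto aldehyde 7 (not isolated)
Conditions: (COCl)2, DMSO, CH2Cl2, −78 °C; Et3N, −78 → −30 °C; then 6, −30 → 23 °C
Reagents that add atoms: none
Why: Swern oxidation of both hydroxyls (each is activated before base is added, so no lactol can form) gives the γ-keto aldehyde, which is trapped in the same flask by an aldehyde-selective, E-selective Wittig reaction with the stabilised formyl ylide; the C7 centre meets only amine base at low temperature.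

Step 5
Reactants: 8 (2E,5S)-7-[(tert-butyldimethylsilyl)oxy]-6-oxo-5-[(triethylsilyl)oxy]hept-2-enal; 9 ethyl vinyl ether
Product: 10 (3S)-1-[(tert-butyldimethylsilyl)oxy]-4-[(2S,4S)-2-ethoxy-3,4-dihydro-2H-pyran-4-yl]-3-[(triethylsilyl)oxy]butan-2-one
Conditions: chiral tridentate Schiff-base Cr(III)Cl catalyst (from 3-(1-adamantyl)-5-methylsalicylaldehyde and cis-1-amino-2-indanol, 5 mol%), 9 (10 equiv), 4 Å MS, TBME, 23 °C
Reagents that add atoms: none
Why: Inverse-electron-demand hetero-Diels–Alder reaction of the enal (as 1-oxadiene) with the vinyl ether under chiral chromium(III) Lewis-acid catalysis, a reaction shown for β-alkyl enals; the catalyst shields one face of the enal and so sets C5 (4S in the pyran) irrespective of the remote C7 centre, the endo mode gives the 2,4-cis acetal, and the enal-derived arm becomes the C3=C4 enol ether.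

Step 6
Reactants: 10 (3S)-1-[(tert-butyldimethylsilyl)oxy]-4-[(2S,4S)-2-ethoxy-3,4-dihydro-2H-pyran-4-yl]-3-[(triethylsilyl)oxy]butan-2-one; 11 trichloroacetyl chloride
Product: 13 methyl (2S,4S)-4-[(2S)-4-[(tert-butyldimethylsilyl)oxy]-3-oxo-2-[(triethylsilyl)oxy]butyl]-2-ethoxy-3,4-dihydro-2H-pyran-5-carboxylate, via trichloromethyl ketone 12 (not isolated)
Conditions: 11, pyridine, CH2Cl2, 0 → 23 °C; then Et3N, MeOH, DMAP (cat.), 0 → 23 °C
Reagents that add atoms: methanol, CO
Why: Electrophilic acylation of the enol ether at its β-carbon C4 (the only enol ether present) and haloform-type methanolysis of the vinylogous trichloromethyl ketone install the C4 ester while the two arms of the ring still differ, so C5 stays a stereocentre; triethylamine is added before methanol so that the medium is never acidic towards the TES ether.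

Step 7
Reactants: 13 methyl (2S,4S)-4-[(2S)-4-[(tert-butyldimethylsilyl)oxy]-3-oxo-2-[(triethylsilyl)oxy]butyl]-2-ethoxy-3,4-dihydro-2H-pyran-5-carboxylate
Product: 14 methyl (4S)-4-[(2S)-4-[(tert-butyldimethylsilyl)oxy]-3-oxo-2-[(triethylsilyl)oxy]butyl]-4H-pyran-3-carboxylate
Conditions: TMSOTf, 2,4,6-collidine, CH2Cl2, −20 → 23 °C
Reagents that add atoms: none
Why: Silyl triflate/pyridine-base elimination of an acetal to an enol ether: the Lewis acid removes the C1 ethoxy group as its silyl ether and collidine takes H9 from the oxocarbenium ion; the hindered pyridine base should not enolise the ketone, the silyl ethers are inert, and no stereocentre is touched because C1 becomes sp2.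

Step 8
Reactants: 14 methyl (4S)-4-[(2S)-4-[(tert-butyldimethylsilyl)oxy]-3-oxo-2-[(triethylsilyl)oxy]butyl]-4H-pyran-3-carboxylate
Product: 15 methyl (1R,4aS,6S,7R,7aS)-7-{[(tert-butyldimethylsilyl)oxy]methyl}-1,7-epoxy-6-[(triethylsilyl)oxy]-1,4a,5,6,7,7a-hexahydrocyclopenta[c]pyran-4-carboxylate (oxygen bridge C8–O–C1)
Conditions: hν (300 nm, Pyrex, base-washed vessel), degassed MeCN (2 mM), −30 °C
Reagents that add atoms: none
Why: Intramolecular Paternò–Büchi [2+2] photocycloaddition, the closest known class being the addition of alkyl ketones to tethered or cyclic enol ethers (and furans) that gives fused 2-alkoxyoxetanes. n→π* excitation of the C8 ketone at 300 nm, where the β-alkoxyacrylate is transparent, is followed by attack on the electron-rich C1=C9 bond: the cyclopentane closes by 5-exo-trig C8–C9 bonding (rule of five) to a 1,4-biradical whose C1 centre is stabilised by O2, and the oxetane closes by O–C1 recombination of that biradical. C9 is fixed because the C6 tether lets C8 reach only the pyran face that carries C6, which forces the cis ring fusion; C1 is fixed because the addition across C1=C9 is suprafacial, so O–C1 forms on the face that already holds C8; C8 is fixed because its oxygen must span to C1 in a four-membered ring, which places C10 on the convex face. All three centres therefore follow from C5 (set in step 5), and the C7 silyloxy group is a spectator on the convex face. The step needs site selectivity for C1=C9 over C3=C4, which the C4 ester secures (vinylogous carbonate, electron-poor), fused rather than crossed regiochemistry, which the three-atom tether secures, and cycloaddition ahead of Norrish type II abstraction of the allylic C5–H, which the electron-rich enol ether, the low temperature and the absence of any other γ-hydrogen favour.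

Step 9
Reactants: 15 methyl (1R,4aS,6S,7R,7aS)-7-{[(tert-butyldimethylsilyl)oxy]methyl}-1,7-epoxy-6-[(triethylsilyl)oxy]-1,4a,5,6,7,7a-hexahydrocyclopenta[c]pyran-4-carboxylate
Product: 16 methyl (1R,4aS,6S,7R,7aS)-7-{[(tert-butyldimethylsilyl)oxy]methyl}-1,7-epoxy-6-hydroxy-1,4a,5,6,7,7a-hexahydrocyclopenta[c]pyran-4-carboxylate
Conditions: HF·pyridine, pyridine (excess), THF, 0 °C
Reagents that add atoms: none
Why: Selective desilylation by fluoride: the secondary triethylsilyl ether is cleaved in the presence of the neopentyl-type primary TBS ether; at this stage O2 is a vinylogous carbonate oxygen, so the acetal ionises slowly and should survive the buffered reagent.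

Step 10
Reactants: 16 methyl (1R,4aS,6S,7R,7aS)-7-{[(tert-butyldimethylsilyl)oxy]methyl}-1,7-epoxy-6-hydroxy-1,4a,5,6,7,7a-hexahydrocyclopenta[c]pyran-4-carboxylate
Product: 17 (1R,4aS,6S,7R,7aS)-7-{[(tert-butyldimethylsilyl)oxy]methyl}-1,7-epoxy-4-(hydroxymethyl)-1,4a,5,6,7,7a-hexahydrocyclopenta[c]pyran-6-ol
Conditions: DIBAL-H (4 equiv), CH2Cl2, −78 °C; Rochelle salt
Reagents that add atoms: none
Why: 1,2-Reduction of the β-alkoxyacrylate ester by DIBAL-H to the C11 allylic alcohol at −78 °C, where the cyclic acetal is not cleaved; extra hydride is consumed by the free C7 hydroxyl.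

Step 11
Reactants: 17 (1R,4aS,6S,7R,7aS)-7-{[(tert-butyldimethylsilyl)oxy]methyl}-1,7-epoxy-4-(hydroxymethyl)-1,4a,5,6,7,7a-hexahydrocyclopenta[c]pyran-6-ol
Product: 18 (1R,4aS,6S,7R,7aS)-4,7-bis{[(tert-butyldimethylsilyl)oxy]methyl}-1,7-epoxy-1,4a,5,6,7,7a-hexahydrocyclopenta[c]pyran-6-ol
Conditions: TBSCl, imidazole, CH2Cl2, 0 °C
Reagents that add atoms: tert-butyldimethylsilyl chloride, CC(C)(C)[Si](C)(C)Cl
Why: Selective silylation of the primary allylic C11 hydroxyl over the hindered secondary C7 hydroxyl, under buffered basic conditions that the now acid-labile oxetane acetal tolerates.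

Step 12
Reactants: 19 p-coumaric acid
Product: 21 (2E)-3-{4-[(tert-butyldimethylsilyl)oxy]phenyl}prop-2-enoic acid, via bis-TBS coumarate 20 (not isolated)
Conditions: TBSCl (2.3 equiv), imidazole, DMF, 23 °C; then AcOH, THF, H2O, 23 °C
Reagents that add atoms: tert-butyldimethylsilyl chloride, CC(C)(C)[Si](C)(C)Cl
Why: Silylation of both the phenol and the carboxyl group, then mild acidic hydrolysis of the labile silyl ester only, gives the O-protected acid with the E double bond unchanged.

Step 13
Reactants: 18 (1R,4aS,6S,7R,7aS)-4,7-bis{[(tert-butyldimethylsilyl)oxy]methyl}-1,7-epoxy-1,4a,5,6,7,7a-hexahydrocyclopenta[c]pyran-6-ol; 21 (2E)-3-{4-[(tert-butyldimethylsilyl)oxy]phenyl}prop-2-enoic acid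
Product: 23 (1R,4aS,6S,7R,7aS)-4,7-bis{[(tert-butyldimethylsilyl)oxy]methyl}-1,7-epoxy-1,4a,5,6,7,7a-hexahydrocyclopenta[c]pyran-6-yl (2E)-3-{4-[(tert-butyldimethylsilyl)oxy]phenyl}prop-2-enoate, via mixed anhydride 22 (not isolated)
Conditions: 21, 2,4,6-trichlorobenzoyl chloride, Et3N, toluene, 23 °C; then 18, DMAP, 23 °C
Reagents that add atoms: 2,4,6-trichlorobenzoyl chloride, O=C(Cl)c1c(Cl)cc(Cl)cc1Cl (its acyl group is held only by intermediate 22)
Why: Yamaguchi esterification: the acid is converted to the mixed anhydride before it meets the substrate, so the acid-labile oxetane acetal sees only basic conditions, and DMAP-catalysed acyl transfer to the free C7 hydroxyl proceeds with retention at C7.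

Step 14
Reactants: 23 (1R,4aS,6S,7R,7aS)-4,7-bis{[(tert-butyldimethylsilyl)oxy]methyl}-1,7-epoxy-1,4a,5,6,7,7a-hexahydrocyclopenta[c]pyran-6-yl (2E)-3-{4-[(tert-butyldimethylsilyl)oxy]phenyl}prop-2-enoate; 24 isovaleric acid
Product: 25 (1S,4aS,6S,7R,7aS)-4,7-bis{[(tert-butyldimethylsilyl)oxy]methyl}-7-hydroxy-1-[(3-methylbutanoyl)oxy]-1,4a,5,6,7,7a-hexahydrocyclopenta[c]pyran-6-yl (2E)-3-{4-[(tert-butyldimethylsilyl)oxy]phenyl}prop-2-enoate
Conditions: 24 (10 equiv), 4 Å MS, CH2Cl2, 0 → 23 °C
Reagents that add atoms: none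
Why: Acidolysis of the strained oxetane acetal by the carboxylic acid, the counterpart of the opening of 1,2-anhydro sugars by carboxylic acids: protonation of the oxetane oxygen and attack of the carboxylate at C1 from the convex β face, anti to the departing C1–O bond and to C8, inverts C1 (1R → 1S), gives the 1β-acyloxy acetal and frees the tertiary C8 hydroxyl.

Step 15
Reactants: 25 (1S,4aS,6S,7R,7aS)-4,7-bis{[(tert-butyldimethylsilyl)oxy]methyl}-7-hydroxy-1-[(3-methylbutanoyl)oxy]-1,4a,5,6,7,7a-hexahydrocyclopenta[c]pyran-6-yl (2E)-3-{4-[(tert-butyldimethylsilyl)oxy]phenyl}prop-2-enoate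
Product: 26 luzonoid A, (1S,4aS,6S,7R,7aS)-7-hydroxy-4,7-bis(hydroxymethyl)-1-[(3-methylbutanoyl)oxy]-1,4a,5,6,7,7a-hexahydrocyclopenta[c]pyran-6-yl (2E)-3-(4-hydroxyphenyl)prop-2-enoate
Conditions: HF·pyridine, pyridine, THF, 0 → 23 °C
Reagents that add atoms: none
Why: Global desilylation by fluoride removes the two primary TBS ethers and the aryl TBS ether under buffered, non-basic conditions, which avoids acyl migration and loss of the anomeric ester; no stereocentre is touched.

Compound list
1 | 2-deoxy-D-ribose (open-chain form) | O=CC[C@H](O)[C@H](O)CO | starting material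
2 | 2-deoxy-D-ribono-1,4-lactone | O=C1C[C@H](O)[C@@H](CO)O1 | intermediate
3 | (4S,5R)-5-{[(tert-butyldimethylsilyl)oxy]methyl}-4-hydroxyoxolan-2-one | O=C1C[C@H](O)[C@@H](CO[Si](C)(C)C(C)(C)C)O1 | intermediate (not isolated)
4 | (4S,5R)-5-{[(tert-butyldimethylsilyl)oxy]methyl}-4-[(triethylsilyl)oxy]oxolan-2-one | O=C1C[C@H](O[Si](CC)(CC)CC)[C@@H](CO[Si](C)(C)C(C)(C)C)O1 | intermediate
5 | (2R,3S)-1-[(tert-butyldimethylsilyl)oxy]-3-[(triethylsilyl)oxy]pentane-2,5-diol | OCC[C@H](O[Si](CC)(CC)CC)[C@H](O)CO[Si](C)(C)C(C)(C)C | intermediate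
6 | (triphenylphosphoranylidene)acetaldehyde | O=CC=P(c1ccccc1)(c1ccccc1)c1ccccc1 | starting material
7 | (3S)-5-[(tert-butyldimethylsilyl)oxy]-4-oxo-3-[(triethylsilyl)oxy]pentanal | O=CC[C@H](O[Si](CC)(CC)CC)C(=O)CO[Si](C)(C)C(C)(C)C | intermediate (not isolated)
8 | (2E,5S)-7-[(tert-butyldimethylsilyl)oxy]-6-oxo-5-[(triethylsilyl)oxy]hept-2-enal | O=C/C=C/C[C@H](O[Si](CC)(CC)CC)C(=O)CO[Si](C)(C)C(C)(C)C | intermediate
9 | ethyl vinyl ether | C=COCC | starting material
10 | (3S)-1-[(tert-butyldimethylsilyl)oxy]-4-[(2S,4S)-2-ethoxy-3,4-dihydro-2H-pyran-4-yl]-3-[(triethylsilyl)oxy]butan-2-one | CCO[C@@H]1C[C@H](C[C@H](O[Si](CC)(CC)CC)C(=O)CO[Si](C)(C)C(C)(C)C)C=CO1 | intermediate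
11 | trichloroacetyl chloride | O=C(Cl)C(Cl)(Cl)Cl | starting material
12 | (3S)-1-[(tert-butyldimethylsilyl)oxy]-4-[(2S,4S)-2-ethoxy-5-(trichloroacetyl)-3,4-dihydro-2H-pyran-4-yl]-3-[(triethylsilyl)oxy]butan-2-one | CCO[C@@H]1C[C@H](C[C@H](O[Si](CC)(CC)CC)C(=O)CO[Si](C)(C)C(C)(C)C)C(C(=O)C(Cl)(Cl)Cl)=CO1 | intermediate (not isolated)
13 | methyl (2S,4S)-4-[(2S)-4-[(tert-butyldimethylsilyl)oxy]-3-oxo-2-[(triethylsilyl)oxy]butyl]-2-ethoxy-3,4-dihydro-2H-pyran-5-carboxylate | CCO[C@@H]1C[C@H](C[C@H](O[Si](CC)(CC)CC)C(=O)CO[Si](C)(C)C(C)(C)C)C(C(=O)OC)=CO1 | intermediate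
14 | methyl (4S)-4-[(2S)-4-[(tert-butyldimethylsilyl)oxy]-3-oxo-2-[(triethylsilyl)oxy]butyl]-4H-pyran-3-carboxylate (key-step precursor) | COC(=O)C1=COC=C[C@@H]1C[C@H](O[Si](CC)(CC)CC)C(=O)CO[Si](C)(C)C(C)(C)C | intermediate
15 | methyl (1R,4aS,6S,7R,7aS)-7-{[(tert-butyldimethylsilyl)oxy]methyl}-1,7-epoxy-6-[(triethylsilyl)oxy]-1,4a,5,6,7,7a-hexahydrocyclopenta[c]pyran-4-carboxylate (key-step product) | COC(=O)C1=CO[C@@H]2O[C@@]3(CO[Si](C)(C)C(C)(C)C)[C@@H]2[C@@H]1C[C@@H]3O[Si](CC)(CC)CC | intermediate
16 | methyl (1R,4aS,6S,7R,7aS)-7-{[(tert-butyldimethylsilyl)oxy]methyl}-1,7-epoxy-6-hydroxy-1,4a,5,6,7,7a-hexahydrocyclopenta[c]pyran-4-carboxylate | COC(=O)C1=CO[C@@H]2O[C@@]3(CO[Si](C)(C)C(C)(C)C)[C@@H]2[C@@H]1C[C@@H]3O | intermediate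
17 | (1R,4aS,6S,7R,7aS)-7-{[(tert-butyldimethylsilyl)oxy]methyl}-1,7-epoxy-4-(hydroxymethyl)-1,4a,5,6,7,7a-hexahydrocyclopenta[c]pyran-6-ol | OCC1=CO[C@@H]2O[C@@]3(CO[Si](C)(C)C(C)(C)C)[C@@H]2[C@@H]1C[C@@H]3O | intermediate
18 | (1R,4aS,6S,7R,7aS)-4,7-bis{[(tert-butyldimethylsilyl)oxy]methyl}-1,7-epoxy-1,4a,5,6,7,7a-hexahydrocyclopenta[c]pyran-6-ol | CC(C)(C)[Si](C)(C)OCC1=CO[C@@H]2O[C@@]3(CO[Si](C)(C)C(C)(C)C)[C@@H]2[C@@H]1C[C@@H]3O | intermediate
19 | p-coumaric acid | OC(=O)/C=C/c1ccc(O)cc1 | starting material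
20 | tert-butyldimethylsilyl (2E)-3-{4-[(tert-butyldimethylsilyl)oxy]phenyl}prop-2-enoate | CC(C)(C)[Si](C)(C)OC(=O)/C=C/c1ccc(O[Si](C)(C)C(C)(C)C)cc1 | intermediate (not isolated)
21 | (2E)-3-{4-[(tert-butyldimethylsilyl)oxy]phenyl}prop-2-enoic acid | OC(=O)/C=C/c1ccc(O[Si](C)(C)C(C)(C)C)cc1 | intermediate
22 | (2E)-3-{4-[(tert-butyldimethylsilyl)oxy]phenyl}prop-2-enoic 2,4,6-trichlorobenzoic anhydride | O=C(OC(=O)/C=C/c1ccc(O[Si](C)(C)C(C)(C)C)cc1)c1c(Cl)cc(Cl)cc1Cl | intermediate (not isolated)
23 | (1R,4aS,6S,7R,7aS)-4,7-bis{[(tert-butyldimethylsilyl)oxy]methyl}-1,7-epoxy-1,4a,5,6,7,7a-hexahydrocyclopenta[c]pyran-6-yl (2E)-3-{4-[(tert-butyldimethylsilyl)oxy]phenyl}prop-2-enoate | CC(C)(C)[Si](C)(C)OCC1=CO[C@@H]2O[C@@]3(CO[Si](C)(C)C(C)(C)C)[C@@H]2[C@@H]1C[C@@H]3OC(=O)/C=C/c4ccc(O[Si](C)(C)C(C)(C)C)cc4 | intermediate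
24 | isovaleric acid | CC(C)CC(O)=O | starting material
25 | (1S,4aS,6S,7R,7aS)-4,7-bis{[(tert-butyldimethylsilyl)oxy]methyl}-7-hydroxy-1-[(3-methylbutanoyl)oxy]-1,4a,5,6,7,7a-hexahydrocyclopenta[c]pyran-6-yl (2E)-3-{4-[(tert-butyldimethylsilyl)oxy]phenyl}prop-2-enoate | CC(C)CC(=O)O[C@@H]1OC=C(CO[Si](C)(C)C(C)(C)C)[C@H]2C[C@H](OC(=O)/C=C/c3ccc(O[Si](C)(C)C(C)(C)C)cc3)[C@](O)(CO[Si](C)(C)C(C)(C)C)[C@@H]12 | intermediate
26 | luzonoid A | CC(C)CC(=O)O[C@@H]1OC=C(CO)[C@H]2C[C@H](OC(=O)/C=C/c3ccc(O)cc3)[C@](O)(CO)[C@@H]12 | target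

Total step count: 15. Longest linear sequence: 14 steps (steps 1–11 and 13–15; step 12 is a one-step side branch).

Steps most likely to fail

Step 8 (key step). The excited ketone may abstract the doubly allylic γ-hydrogen at C5 (Norrish type II cleavage or cyclobutanol formation) faster than it adds to C1=C9, or the biradical may close in the crossed sense. Fallback: the same two bonds are made in the ground state. Setting out from 14, a Lewis acid (Me2AlCl, CH2Cl2, −78 °C) activates the C8 ketone for a Mukaiyama–Prins attack by C9 of the enol ether. The metal alkoxide formed sits next to the C1 oxocarbenium ion and collapses onto it, the stepwise thermal [2+2] path by which carbonyl compounds and electron-rich alkenes give 2-alkoxyoxetanes. Only the C8 epimer whose oxygen can reach C1 can close and the other reverts, so the route is re-entered at 15 and no new compound is made (F0).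

Step 7. The ester-deactivated acetal may ionise too slowly, so that forcing conditions bring loss of the TES ether, enolisation next to C7, or isomerisation of the 4H-pyran. Fallback: setting out from 13, dimethylboron bromide (CH2Cl2, −78 °C) exchanges the anomeric ethoxy group for bromide to give the anomeric bromide F1. This is used cold without purification, and DBU (−78 → 0 °C) then removes hydrogen bromide by E2 elimination and returns the route to 14.

Step 14. A free oxocarbenium ion may be captured on both faces (loss of facial selectivity at C1), the acid may add to the C3=C4 enol ether, or traces of water may hydrolyse the acetal. Fallback: setting out from 23, the oxetane acetal is hydrolysed on purpose (PPTS cat., THF/H2O, 0 °C) to the lactol F2, whose hemiacetal hydroxyl equilibrates. The hemiacetal is then acylated, far faster than the tertiary C8 hydroxyl, with isovaleric anhydride, Et3N and DMAP (cat.) in CH2Cl2 at −40 °C. The β-ester, preferred sterically and by the anomeric effect, should predominate, and the route is re-entered at 25.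

Further compounds
F0 | step 8 | none | none
F1 | step 7 | methyl (2R,4S)-2-bromo-4-[(2S)-4-[(tert-butyldimethylsilyl)oxy]-3-oxo-2-[(triethylsilyl)oxy]butyl]-3,4-dihydro-2H-pyran-5-carboxylate (drawn as one anomer) | Br[C@@H]1C[C@H](C[C@H](O[Si](CC)(CC)CC)C(=O)CO[Si](C)(C)C(C)(C)C)C(C(=O)OC)=CO1
F2 | step 14 | (1R,4aS,6S,7R,7aS)-4,7-bis{[(tert-butyldimethylsilyl)oxy]methyl}-1,7-dihydroxy-1,4a,5,6,7,7a-hexahydrocyclopenta[c]pyran-6-yl (2E)-3-{4-[(tert-butyldimethylsilyl)oxy]phenyl}prop-2-enoate | O[C@@H]1OC=C(CO[Si](C)(C)C(C)(C)C)[C@H]2C[C@H](OC(=O)/C=C/c3ccc(O[Si](C)(C)C(C)(C)C)cc3)[C@](O)(CO[Si](C)(C)C(C)(C)C)[C@@H]12
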